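The numbers in the tables come from a simulation on assumed constants; noise was put on by code.

One point of product, one percent of the substrate charged, is a different amount of substance in each flask, and so it costs a different share of partner.

| setting | cedar | larch | flask |
|---|---|---|---|
| substrate | 0.14 M (fed, over 1.0 h) | 0.22 M (fed, over 1.0 h) | 0.10 M (fed, over 1.0 h) |
| partner | 0.13 M | 0.13 M | 0.130 M |
| remark | run made earlier | run made earlier |  |
| time |  |  | 30 h |

| run | time / h | product / % | intermediate / % |
|---|---|---|---|
| cedar | 1.33 | 0 | 1 |
| cedar | 2.00 | 0 | 4 |
| cedar | 3.00 | 0 | 8 |
| cedar | 5.00 | 2 | 15 |
| cedar | 8.00 | 3 | 18 |
| cedar | 12.0 | 6 | 28 |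
| cedar | 20.0 | 10 | 37 |
| larch | 2.50 | 4 | 9 |
| larch | 5.00 | 0 | 13 |
| larch | 8.00 | 5 | 23 |
| larch | 10.0 | 3 | 22 |
| larch | 12.0 | 3 | 28 |
| larch | 15.0 | 7 | 29 |
| larch | 20.0 | 11 | 38 |

(scatter of a reading: 2 percentage points)

* at 30 h, what has stopped the reaction, if anything has (the partner has run out first / all of the substrate has reacted / forward and back rates have come level / it is still moving)
* product at 30 h, in percent of the substrate charged
* intermediate at 30 h, in percent of the substrate charged

- the reaction counts as stopped when no species that holds the substrate changes by six tenths of a point or more over the second half of the time

So I take as my yardstick the partner price: the points of partner's own charge spent per point of substrate charged that is spent one for one, c substrate over c partner. For the flask it is 0.769, for larch 1.69.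

Ina and Tom use this price differently. Ina holds that partner is taken up as soon as substrate reacts, so she charges it on product plus intermediate. That puts larch at 82.9% of its partner spent by 20.0 h and cedar at 50.6%, so she expects partner to govern these flasks. Tom answers that the two runs then read 49.0% and 47.0% converted, level within the scatter, so substrate reacts by itself and the price is charged on product alone. Partner then stays nearly constant, and the last step is pseudo-first-order.

I reckon with Tom. In a chain, product grows at a rate proportional to the intermediate standing. I take intermediate as a rough straight rise up to its readings at 20.0 h and then as level up to 30 h, so the product gained after 20.0 h is the mean product reading times 2 times the added time over 20.0 h, and the flask reaches about 21.0%, an estimate that carries the scatter of those readings. That costs 16.2% of the partner. In the flask substrate is the limiting reagent, 0.10 M against 0.130 M, so even full conversion to product costs 76.9%.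

The forecast, on Tom's side, says it is still moving, with 21% product and 42% intermediate: “Partner is the same and substrate is lower, so nothing should run out.”

At 30 h in the flask it is still moving, with 22.4% product and 42.7% intermediate.

    partner + intermediate ⇌ product (K = 20.0 M⁻¹, k = 7.20 × 10⁻⁵ M⁻¹ s⁻¹)
    substrate → intermediate (k = 9.90 × 10⁻⁶ s⁻¹)

Partner stands at 83%, so 17.2% has gone, against the 16.2% I reckoned, and Tom's charging holds. Ina's view gets its region at high substrate: with partner held, 0.403 M of substrate is the nearest charge above the flask's at which the intermediate answer has moved by 5 points. A neighbour flask with 0.078 M of partner has the price 1.28, so its 14.9% product should cost 19.0% of its partner, and 81% of that partner stands there at 30.0 h.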